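**Retrosynthetic overview**

1. The strategy rests on ring B: C2' OH and C4' OCH3 are meta with C3' and C5' unsubstituted, C1' carries the diaryl ether oxygen and C6' the CH2OAc. This is the resorcinol monomethyl ether pattern that a vinylketene–alkoxyacetylene benzannulation produces.
2. Ring B (formed last) is cut at C2'–C3' and C4'–C5' (to methoxyacetylene) and at C1'–C2' (6π closure), giving a 4-aryloxy-3-(acetoxymethyl)cyclobutenone whose sp3 carbon (future C1') already carries ring A (C1 CO2Me, C2 O-MOM, C4 CH3, C6 O) through oxygen.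
3. The four-membered ring is cut to an aryloxyketene and methoxyacetylene ([2+2]). The resulting 3-OCH3 group is then exchanged for CH2OH by addition of a hydroxymethyl-anion equivalent with carbonyl transposition, followed by acetylation, because monosubstituted ketenes do not add usefully to an unactivated alkyne such as propargyl acetate.
4. The ketene derives from the aryloxyacetic acid obtained by MOM protection and O-alkylation of methyl 2,6-dihydroxy-4-methylbenzoate.
5. Ring order: ring A is bought, the cyclobutenone is formed in step 5, ring B in step 9, and MOM removal ends the route.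

Key step: step 9

Assumption: methoxyacetylene (b.p. about 23 °C) is treated as not reliably purchasable, so it is made in step 4 and kept as a cold stock solution; every cyclobutenone is racemic at the aryloxy-bearing carbon, which becomes the achiral C1'.

**Route**

Step 1
Reactants: 1 methyl 2,6-dihydroxy-4-methylbenzoate
Product: 2 methyl 2-hydroxy-6-(methoxymethoxy)-4-methylbenzoate
Conditions: MOMCl (1.05 equiv), i-Pr2NEt, CH2Cl2, 0 °C to rt
Reagents that add atoms: chloromethyl methyl ether, COCCl
Why: Williamson-type O-alkylation (MOM protection) of one of two equivalent phenols; once one is etherified the other is held in a hydrogen bond to the ester carbonyl, so one equivalent of reagent should stop at the mono-ether.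

Step 2
Reactants: 2 methyl 2-hydroxy-6-(methoxymethoxy)-4-methylbenzoate; 3 benzyl bromoacetate
Product: 4 methyl 2-[2-(benzyloxy)-2-oxoethoxy]-6-(methoxymethoxy)-4-methylbenzoate
Conditions: K2CO3, DMF, 50 °C
Reagents that add atoms: none
Why: Williamson ether synthesis, the phenoxide displacing bromide from the α-bromo ester by SN2; K2CO3 is too weak a base to trigger Dieckmann closure onto the neighbouring methyl ester.

Step 3
Reactants: 4 methyl 2-[2-(benzyloxy)-2-oxoethoxy]-6-(methoxymethoxy)-4-methylbenzoate
Product: 5 [2-(methoxycarbonyl)-3-(methoxymethoxy)-5-methylphenoxy]acetic acid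
Conditions: H2 (1 atm), 10% Pd/C, EtOAc, rt
Reagents that add atoms: none
Why: Hydrogenolysis of the benzyl ester frees the acid while the methyl ester, MOM ether and aryl ether are inert.

Step 4
Reactants: 6 chloroacetaldehyde dimethyl acetal
Product: 8 methoxyacetylene, via sodium methoxyethynide 7 (not isolated)
Conditions: NaNH2 (3 equiv), liq. NH3, −33 °C; evaporate NH3; sat. aq. NaCl, −20 °C; distil into a −78 °C trap
Reagents that add atoms: none
Why: Double β-elimination (methanol, then HCl) from the chloroacetal by sodium amide gives the sodium acetylide, a known preparation of alkoxyacetylenes, and aqueous quench with distillation should deliver 8.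

Step 5
Reactants: 5 [2-(methoxycarbonyl)-3-(methoxymethoxy)-5-methylphenoxy]acetic acid; 8 methoxyacetylene
Product: 11 racemic methyl 2-[(2-methoxy-4-oxocyclobut-2-en-1-yl)oxy]-6-(methoxymethoxy)-4-methylbenzoate, via acid chloride 9 (not isolated), via aryloxyketene 10 (not isolated)
Conditions: Me2C=C(Cl)NMe2 (1.1 equiv), CH2Cl2, 0 °C to rt; then 8 (3 equiv), Et3N (slow addition), CH2Cl2, 0 °C to rt
Reagents that add atoms: none
Why: The α-chloroenamine converts the acid into its chloride without HCl (MOM kept), Et3N dehydrochlorinates it to the aryloxyketene, and ketene–ynol ether [2+2] cycloaddition follows with the nucleophilic CH of methoxyacetylene bonding to the ketene carbon, so OCH3 ends on C3 and OAr on C4; the new stereocentre forms racemic and is erased in step 9.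

Step 6
Reactants: 12 (tributylstannyl)methanol; 13 ethyl vinyl ether
Product: 14 tributyl[(1-ethoxyethoxy)methyl]stannane
Conditions: PPTS (cat.), CH2Cl2, 0 °C to rt
Reagents that add atoms: none
Why: Acid-catalysed addition of the alcohol to the enol ether (acetal protection) gives the α-alkoxystannane that serves as hydroxymethyl-anion precursor; the acetal stereocentre is racemic and is lost in step 7.

Step 7
Reactants: 11 racemic methyl 2-[(2-methoxy-4-oxocyclobut-2-en-1-yl)oxy]-6-(methoxymethoxy)-4-methylbenzoate; 14 tributyl[(1-ethoxyethoxy)methyl]stannane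
Product: 17 racemic methyl 2-{[2-(hydroxymethyl)-4-oxocyclobut-2-en-1-yl]oxy}-6-(methoxymethoxy)-4-methylbenzoate, via alkoxymethyllithium 15 (not isolated), via tertiary carbinol 16 (not isolated)
Conditions: 14 (1.3 equiv), n-BuLi (1.2 equiv), THF, −78 °C; add 11, −78 °C; then 1 M aq. HCl, THF, 0 °C
Reagents that add atoms: water, O
Why: Tin–lithium exchange gives the α-alkoxyalkyllithium, which should add 1,2 to the strained vinylogous-ester carbonyl in preference to the doubly ortho-substituted benzoate; dilute acid then effects a Stork–Danheiser-type carbonyl transposition with loss of methanol and cleaves the ethoxyethyl acetal far faster than the MOM ether, and because the aryloxy carbon adjoins both C1 and C3 the same constitution results whichever carbon is attacked.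

Step 8
Reactants: 17 racemic methyl 2-{[2-(hydroxymethyl)-4-oxocyclobut-2-en-1-yl]oxy}-6-(methoxymethoxy)-4-methylbenzoate
Product: 18 racemic methyl 2-{[2-(acetoxymethyl)-4-oxocyclobut-2-en-1-yl]oxy}-6-(methoxymethoxy)-4-methylbenzoate
Conditions: Ac2O, pyridine, CH2Cl2, 0 °C
Reagents that add atoms: acetic anhydride, CC(=O)OC(C)=O
Why: O-Acylation of the primary alcohol under mild amine base at 0 °C, which should leave the enone and the MOM ether untouched.

Step 9
Reactants: 18 racemic methyl 2-{[2-(acetoxymethyl)-4-oxocyclobut-2-en-1-yl]oxy}-6-(methoxymethoxy)-4-methylbenzoate; 8 methoxyacetylene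
Product: 23 methyl 2-[2-(acetoxymethyl)-6-hydroxy-4-methoxyphenoxy]-6-(methoxymethoxy)-4-methylbenzoate, via vinylketene 19 (not isolated), via alkenylcyclobutenone 20 (not isolated), via dienylketene 21 (not isolated), via cyclohexadienone 22 (not isolated)
Conditions: 8 (4 equiv), toluene (0.05 M), sealed tube, 80 °C then 110 °C
Reagents that add atoms: none
Why: Heating should open the cyclobutenone by conrotatory 4π electrocyclic cleavage of the C(=O)–C(OAr) bond, the aryloxy donor turning outward, to give vinylketene 19, whose ketene C=C undergoes [2+2] cycloaddition with methoxyacetylene: the nucleophilic CH of the ynol ether bonds to the ketene carbon (C2'–C3') and the methoxy-bearing carbon to the ketene α-carbon (C4'–C5'), giving 20. A second, reversible 4π opening gives dienylketene 21, and the isomer with the alkenyl group turned toward the ketene closes ring B by thermal disrotatory 6π electrocyclisation between the ketene carbon C2' and the aryloxy-bearing C1' (six-membered carbocycle), after which dienone 22 tautomerises to phenol 23. The closest known reaction type is the Danheiser benzannulation of cyclobutenones with alkoxyacetylenes, and outward rotation of an oxygen substituent on the sp3 carbon is the behaviour that underlies the Moore rearrangement of 4-oxygenated cyclobutenones. No stereocentre survives, since the racemic sp3 carbon of 18 becomes aromatic C1'. The step needs regioselectivity in the ketene–alkyne [2+2], which the polarisation of methoxyacetylene should secure. It also needs capture of 19 to outrun ketene dimerisation and acylation of the product phenol, which excess alkyne and dilution favour, and no basic treatment is used so that the benzylic acetate and MOM ether are kept.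

Step 10
Reactants: 23 methyl 2-[2-(acetoxymethyl)-6-hydroxy-4-methoxyphenoxy]-6-(methoxymethoxy)-4-methylbenzoate
Product: 24 betaethrin A
Conditions: TFA/CH2Cl2 (1:5), H2O (2 equiv), 0 °C to rt
Reagents that add atoms: none
Why: Acid-catalysed cleavage of the aryl MOM acetal with water trapping the methoxymethyl cation; the benzylic acetate, methyl ester and diaryl ether should be stable to this brief exposure.

**Compound list**

1 | methyl 2,6-dihydroxy-4-methylbenzoate | COC(=O)c1c(O)cc(C)cc1O | starting material
2 | methyl 2-hydroxy-6-(methoxymethoxy)-4-methylbenzoate | COC(=O)c1c(O)cc(C)cc1OCOC | intermediate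
3 | benzyl bromoacetate | O=C(CBr)OCc1ccccc1 | starting material
4 | methyl 2-[2-(benzyloxy)-2-oxoethoxy]-6-(methoxymethoxy)-4-methylbenzoate | COC(=O)c1c(OCOC)cc(C)cc1OCC(=O)OCc1ccccc1 | intermediate
5 | [2-(methoxycarbonyl)-3-(methoxymethoxy)-5-methylphenoxy]acetic acid | COC(=O)c1c(OCOC)cc(C)cc1OCC(=O)O | intermediate
6 | chloroacetaldehyde dimethyl acetal (2-chloro-1,1-dimethoxyethane) | COC(CCl)OC | starting material
7 | sodium methoxyethynide | [Na+].[C-]#COC | intermediate
8 | methoxyacetylene | C#COC | intermediate
9 | methyl 2-(2-chloro-2-oxoethoxy)-6-(methoxymethoxy)-4-methylbenzoate (acid chloride) | COC(=O)c1c(OCOC)cc(C)cc1OCC(=O)Cl | intermediate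
10 | methyl 2-(methoxymethoxy)-4-methyl-6-[(2-oxoethenyl)oxy]benzoate (aryloxyketene) | COC(=O)c1c(OCOC)cc(C)cc1OC=C=O | intermediate
11 | racemic methyl 2-[(2-methoxy-4-oxocyclobut-2-en-1-yl)oxy]-6-(methoxymethoxy)-4-methylbenzoate | COC(=O)c1c(OCOC)cc(C)cc1OC1C(=O)C=C1OC | intermediate
12 | (tributylstannyl)methanol | CCCC[Sn](CCCC)(CCCC)CO | starting material
13 | ethyl vinyl ether | C=COCC | starting material
14 | tributyl[(1-ethoxyethoxy)methyl]stannane (racemic acetal) | CCCC[Sn](CCCC)(CCCC)COC(C)OCC | intermediate
15 | [(1-ethoxyethoxy)methyl]lithium | [Li]COC(C)OCC | intermediate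
16 | methyl 2-({4-[(1-ethoxyethoxy)methyl]-4-hydroxy-2-methoxycyclobut-2-en-1-yl}oxy)-6-(methoxymethoxy)-4-methylbenzoate (diastereomer mixture) | COC(=O)c1c(OCOC)cc(C)cc1OC1C(OC)=CC1(O)COC(C)OCC | intermediate
17 | racemic methyl 2-{[2-(hydroxymethyl)-4-oxocyclobut-2-en-1-yl]oxy}-6-(methoxymethoxy)-4-methylbenzoate | COC(=O)c1c(OCOC)cc(C)cc1OC1C(=O)C=C1CO | intermediate
18 | racemic methyl 2-{[2-(acetoxymethyl)-4-oxocyclobut-2-en-1-yl]oxy}-6-(methoxymethoxy)-4-methylbenzoate | COC(=O)c1c(OCOC)cc(C)cc1OC1C(=O)C=C1COC(C)=O | intermediate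
19 | vinylketene: methyl 2-{[(1Z)-2-(acetoxymethyl)-4-oxobuta-1,3-dien-1-yl]oxy}-6-(methoxymethoxy)-4-methylbenzoate (aryloxy trans to the ketene arm) | COC(=O)c1c(OCOC)cc(C)cc1O/C=C(/C=C=O)COC(C)=O | intermediate
20 | alkenylcyclobutenone: racemic methyl 2-{[(1Z)-3-acetoxy-2-(2-methoxy-4-oxocyclobut-2-en-1-yl)prop-1-en-1-yl]oxy}-6-(methoxymethoxy)-4-methylbenzoate | COC1=CC(=O)C1/C(COC(C)=O)=C/Oc1cc(C)cc(OCOC)c1C(=O)OC | intermediate
21 | dienylketene ArO–CH=C(CH2OAc)–CH=C(OCH3)–CH=C=O (Ar = ring A; ketene arm and C(CH2OAc) cis on the central double bond) | O=C=C/C(OC)=C\C(COC(C)=O)=C\Oc1cc(C)cc(OCOC)c1C(=O)OC | intermediate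
22 | racemic 6-aryloxy-5-(acetoxymethyl)-3-methoxycyclohexa-2,4-dien-1-one (aryl = ring A) | COC1=CC(=O)C(Oc2cc(C)cc(OCOC)c2C(=O)OC)C(COC(C)=O)=C1 | intermediate
23 | methyl 2-[2-(acetoxymethyl)-6-hydroxy-4-methoxyphenoxy]-6-(methoxymethoxy)-4-methylbenzoate | COC(=O)c1c(OCOC)cc(C)cc1Oc1c(O)cc(OC)cc1COC(C)=O | intermediate
24 | betaethrin A, methyl 2-[2-(acetoxymethyl)-6-hydroxy-4-methoxyphenoxy]-6-hydroxy-4-methylbenzoate | COC(=O)c1c(O)cc(C)cc1Oc1c(O)cc(OC)cc1COC(C)=O | target

**Step count**

Total step count: 10 (steps 4 and 6 prepare reagents).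
Longest linear sequence: 8 steps (1, 2, 3, 5, 7, 8, 9, 10).

**Steps most likely to fail, with fallbacks**

Step 9. The vinylketene may be consumed by dimerisation, or by acylating the phenol already formed, before the volatile alkyne captures it; such ester by-products could not be cleaved with base without losing the acetate. The fallback abandons the benzannulation and brings ring B in as an arene. It sets out from phenol 2 and comes back at 24.
- Commercial 2-hydroxy-4-methoxybenzaldehyde (COc1ccc(C=O)c(O)c1) would be protected (MOMCl, i-Pr2NEt) to 4-methoxy-2-(methoxymethoxy)benzaldehyde F1.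
- Baeyer–Villiger oxidation and methanolysis (mCPBA; then K2CO3, MeOH) would give 4-methoxy-2-(methoxymethoxy)phenol F2.
- Magnesium-mediated ortho-formylation (MgCl2, Et3N, paraformaldehyde, MeCN, reflux) at the only free ortho position would give 2-hydroxy-5-methoxy-3-(methoxymethoxy)benzaldehyde F3.
- Tf2O/pyridine would give 2-formyl-4-methoxy-6-(methoxymethoxy)phenyl trifluoromethanesulfonate F4.
- Phenol 2 would be O-arylated with F4 (Pd(OAc)2, 2-(di-tert-butylphosphino)-2',4',6'-triisopropylbiphenyl, K3PO4, toluene, 100 °C) to methyl 2-[2-formyl-4-methoxy-6-(methoxymethoxy)phenoxy]-6-(methoxymethoxy)-4-methylbenzoate F5.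
- NaBH4 in MeOH would give methyl 2-[2-(hydroxymethyl)-4-methoxy-6-(methoxymethoxy)phenoxy]-6-(methoxymethoxy)-4-methylbenzoate F6, and Ac2O/pyridine would give methyl 2-[2-(acetoxymethyl)-4-methoxy-6-(methoxymethoxy)phenoxy]-6-(methoxymethoxy)-4-methylbenzoate F7.
- TFA/CH2Cl2 with a little water would remove both MOM ethers to give 24.

Step 5. The aryloxyketene may dimerise or oligomerise faster than it cycloadds. The fallback replaces the ketene by a more electrophilic keteniminium ion, which adds to an unactivated alkyne. It sets out from acid 5 and comes back at 18, so steps 6 to 8 are no longer needed.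
- Amide coupling (Me2NH·HCl, EDC, i-Pr2NEt) would give 2-[2-(methoxycarbonyl)-3-(methoxymethoxy)-5-methylphenoxy]-N,N-dimethylacetamide F8.
- Tf2O and 2,4,6-collidine in CH2Cl2 would generate the keteniminium triflate F9.
- [2+2] cycloaddition with propargyl acetate (CC(=O)OCC#C) in refluxing 1,2-dichloroethane would give the cyclobuteniminium triflate F10, the iminium carbon bonding to the terminal alkyne carbon.
- Aqueous NaHCO3 hydrolysis would give 18.

Step 7. The organolithium may deprotonate the aryloxy-bearing carbon or add to the ring A ester, and the acid step must unmask the carbinol and the ethoxyethyl acetal without eroding the MOM ether. The fallback removes the need for acetal discrimination and postpones the acetate to the end. It sets out from 11 and comes back at 24.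
- Commercial tributyl[(methoxymethoxy)methyl]stannane (n-BuLi, THF, −78 °C, then anhydrous CeCl3 to lower basicity) would add to 11, and brief dilute acid would give methyl 2-({2-[(methoxymethoxy)methyl]-4-oxocyclobut-2-en-1-yl}oxy)-6-(methoxymethoxy)-4-methylbenzoate F11.
- Benzannulation with 8 as in step 9 would give methyl 2-{2-hydroxy-4-methoxy-6-[(methoxymethoxy)methyl]phenoxy}-6-(methoxymethoxy)-4-methylbenzoate F12.
- HCl in MeOH at 45 °C would remove both MOM groups to give methyl 2-hydroxy-6-[2-hydroxy-6-(hydroxymethyl)-4-methoxyphenoxy]-4-methylbenzoate F13.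
- Candida antarctica lipase B with vinyl acetate would acetylate the aliphatic hydroxyl in preference to the two phenols, giving 24.

**Further compounds**

F1 | step 9 | 4-methoxy-2-(methoxymethoxy)benzaldehyde | COCOc1cc(OC)ccc1C=O
F2 | step 9 | 4-methoxy-2-(methoxymethoxy)phenol | COCOc1cc(OC)ccc1O
F3 | step 9 | 2-hydroxy-5-methoxy-3-(methoxymethoxy)benzaldehyde | COCOc1cc(OC)cc(C=O)c1O
F4 | step 9 | 2-formyl-4-methoxy-6-(methoxymethoxy)phenyl trifluoromethanesulfonate | COCOc1cc(OC)cc(C=O)c1OS(=O)(=O)C(F)(F)F
F5 | step 9 | methyl 2-[2-formyl-4-methoxy-6-(methoxymethoxy)phenoxy]-6-(methoxymethoxy)-4-methylbenzoate | COC(=O)c1c(OCOC)cc(C)cc1Oc1c(OCOC)cc(OC)cc1C=O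
F6 | step 9 | methyl 2-[2-(hydroxymethyl)-4-methoxy-6-(methoxymethoxy)phenoxy]-6-(methoxymethoxy)-4-methylbenzoate | COC(=O)c1c(OCOC)cc(C)cc1Oc1c(OCOC)cc(OC)cc1CO
F7 | step 9 | methyl 2-[2-(acetoxymethyl)-4-methoxy-6-(methoxymethoxy)phenoxy]-6-(methoxymethoxy)-4-methylbenzoate | COC(=O)c1c(OCOC)cc(C)cc1Oc1c(OCOC)cc(OC)cc1COC(C)=O
F8 | step 5 | 2-[2-(methoxycarbonyl)-3-(methoxymethoxy)-5-methylphenoxy]-N,N-dimethylacetamide | COC(=O)c1c(OCOC)cc(C)cc1OCC(=O)N(C)C
F9 | step 5 | N-{2-[2-(methoxycarbonyl)-3-(methoxymethoxy)-5-methylphenoxy]ethenylidene}-N-methylmethanaminium trifluoromethanesulfonate (keteniminium salt) | COC(=O)c1c(OCOC)cc(C)cc1OC=C=[N+](C)C.[O-]S(=O)(=O)C(F)(F)F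
F10 | step 5 | racemic N-{3-(acetoxymethyl)-4-[2-(methoxycarbonyl)-3-(methoxymethoxy)-5-methylphenoxy]cyclobut-2-en-1-ylidene}-N-methylmethanaminium trifluoromethanesulfonate | COC(=O)c1c(OCOC)cc(C)cc1OC1C(=[N+](C)C)C=C1COC(C)=O.[O-]S(=O)(=O)C(F)(F)F
F11 | step 7 | racemic methyl 2-({2-[(methoxymethoxy)methyl]-4-oxocyclobut-2-en-1-yl}oxy)-6-(methoxymethoxy)-4-methylbenzoate | COC(=O)c1c(OCOC)cc(C)cc1OC1C(=O)C=C1COCOC
F12 | step 7 | methyl 2-{2-hydroxy-4-methoxy-6-[(methoxymethoxy)methyl]phenoxy}-6-(methoxymethoxy)-4-methylbenzoate | COC(=O)c1c(OCOC)cc(C)cc1Oc1c(O)cc(OC)cc1COCOC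
F13 | step 7 | methyl 2-hydroxy-6-[2-hydroxy-6-(hydroxymethyl)-4-methoxyphenoxy]-4-methylbenzoate | COC(=O)c1c(O)cc(C)cc1Oc1c(O)cc(OC)cc1CO
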